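**Plan**

1. Retrosynthetic cuts, in order:
   - the C5–CH2 bond of the 3-hydroxy-3-methylbutyl chain (alkyne coupling plus hydrogenation);
   - the furan O1–C2 bond (cyclodehydration);
   - the C3–C3a bond (undone as a 1,2-aryl shift, which gives back a chalcone);
   - the chalcone Cα=Cβ bond (aldol condensation).
2. Enabling feature: C2, C3 and the formyl carbon form a three-carbon chain with its two aryl groups on adjacent atoms, the 2-methoxy-4-hydroxyphenyl ring on C2 and benzo carbon C3a on C3. This is a chalcone whose trioxygenated ring has moved from the formyl carbon to C3. O1 on C7a is an ortho oxygen of that same ring, placed to close on the former carbonyl carbon C2.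
3. Forward order: both benzene rings are bought and decorated, and the aldol condensation joins them through the C3 chain. The aryl shift makes C3–C3a, and the furan, the only ring built, closes by O1–C2. The side chain is attached last at C5 and saturated while the benzyl ethers are cleaved.
4. Regiochemistry: of the two ortho oxygens of the migrating ring, the MOM-protected one (next to the ring C–H) becomes O1. The benzylated one (next to iodine) becomes the C4 hydroxyl, so the iodine marks C5.
5. Stereochemistry: the target has no stereogenic element. The E alkene is consumed in the shift, and the sp3 centres formed on the way are racemic and vanish on aromatisation.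

Key step: step 8

Remark on the chemistry: the target SMILES holds no stereocentre and no stereogenic double bond. The compound is achiral, so the demand for a single enantiomer is met by the constitution alone.

**Route**

Step 1
Reactants: 1 2,4,6-trimethoxybenzaldehyde
Product: 2 2,6-dihydroxy-4-methoxybenzaldehyde
Conditions: AlCl3 (5 equiv), CH2Cl2, 0 °C to reflux; then 1 M HCl
Reagents that add atoms: none
Why: Chelation-directed Lewis-acid ether cleavage, in which aluminium bridges the formyl oxygen and a flanking methoxy oxygen so that chloride dealkylates only the two ortho ethers and the non-chelating para ether is kept, as is known for 2,6-dimethoxybenzaldehydes.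

Step 2
Reactants: 2 2,6-dihydroxy-4-methoxybenzaldehyde
Product: 3 2-hydroxy-4-methoxy-6-(methoxymethoxy)benzaldehyde
Conditions: MOMCl (1.05 equiv), iPr2NEt (1.2 equiv), CH2Cl2, 0 °C
Reagents that add atoms: chloromethyl methyl ether, COCCl
Why: O-alkylation of one of two symmetry-equivalent phenols; once one oxygen is capped, the other is held in a strong hydrogen bond to the formyl oxygen and is too weak a nucleophile for one equivalent of MOMCl with an amine base, the usual behaviour of 2,6-dihydroxyaryl carbonyl compounds.

Step 3
Reactants: 3 2-hydroxy-4-methoxy-6-(methoxymethoxy)benzaldehyde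
Product: 4 2-hydroxy-3-iodo-4-methoxy-6-(methoxymethoxy)benzaldehyde
Conditions: BnMe3N·ICl2 (1.0 equiv), NaHCO3, CH2Cl2–MeOH, rt
Reagents that add atoms: benzyltrimethylammonium dichloroiodate, C[N+](C)(C)Cc1ccccc1.Cl[I-]Cl
Why: Buffered electrophilic aromatic iodination, which in 2-hydroxy-4,6-dialkoxyaryl carbonyl compounds goes to the carbon next to the chelated hydroxyl rather than between the two ethers, while the bicarbonate protects the MOM group; the site is to be checked by NOE from the remaining ArH to both OCH3 and OCH2O.

Step 4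
Reactants: 4 2-hydroxy-3-iodo-4-methoxy-6-(methoxymethoxy)benzaldehyde
Product: 5 2-(benzyloxy)-3-iodo-4-methoxy-6-(methoxymethoxy)benzaldehyde
Conditions: BnBr, K2CO3, DMF, 60 °C
Reagents that add atoms: benzyl bromide, BrCc1ccccc1
Why: Williamson ether synthesis; warm carbonate in a dipolar aprotic solvent breaks the chelate and the phenoxide is benzylated despite its two ortho neighbours, while aldehyde, MOM ether and aryl iodide are inert.

Step 5
Reactants: 6 2,4-dihydroxyacetophenone
Product: 7 4-(benzyloxy)-2-hydroxyacetophenone
Conditions: BnBr (1.05 equiv), K2CO3, acetone, reflux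
Reagents that add atoms: benzyl bromide, BrCc1ccccc1
Why: Selective Williamson etherification of the more acidic, non-chelated 4-hydroxyl, a standard differentiation of resacetophenone.

Step 6
Reactants: 7 4-(benzyloxy)-2-hydroxyacetophenone
Product: 8 4-(benzyloxy)-2-methoxyacetophenone
Conditions: MeI, K2CO3, DMF, rt to 40 °C
Reagents that add atoms: iodomethane, CI
Why: Williamson methylation of the remaining chelated phenol, which proceeds readily in DMF with an unhindered electrophile.

Step 7
Reactants: 5 2-(benzyloxy)-3-iodo-4-methoxy-6-(methoxymethoxy)benzaldehyde; 8 4-(benzyloxy)-2-methoxyacetophenone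
Product: 10 (E)-1-[4-(benzyloxy)-2-methoxyphenyl]-3-[2-(benzyloxy)-3-iodo-4-methoxy-6-(methoxymethoxy)phenyl]prop-2-en-1-one, via aldol adduct 9 (not isolated)
Conditions: KOH (50% aq.), EtOH–THF, rt
Reagents that add atoms: none
Why: Claisen–Schmidt condensation of a methyl ketone with a non-enolisable aldehyde, well known for 2,4,6-trialkoxybenzaldehydes; E1cB loss of water from 9 gives the more stable E enone, and all ethers and the aryl iodide tolerate hydroxide.

Step 8
Reactants: 10 (E)-chalcone
Product: 12 rac-1-[4-(benzyloxy)-2-methoxyphenyl]-2-[2-(benzyloxy)-3-iodo-4-methoxy-6-(methoxymethoxy)phenyl]-3,3-dimethoxypropan-1-one, via iodane adduct 11 (not isolated)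
Conditions: PhI(OH)OTs (1.2 equiv), MeOH–CH2Cl2, 0 °C to rt
Reagents that add atoms: methanol, CO
Why: Oxidative 1,2-aryl migration of a chalcone by iodine(III) in methanol, the hypervalent-iodine counterpart of the thallium(III) nitrate rearrangement that leads to isoflavone precursors: the iodane adds to the enone C=C while methanol enters at the benzylic β-carbon (adduct 11), and PhI then leaves the α-carbon with help from the ipso carbon of the trioxygenated ring through a spiro phenonium ion. Opening of the bridged ion at the β-carbon leaves that ring on the α-carbon (the later C3–C3a bond) and an oxocarbenium ion at the β-carbon, which a second methanol traps as the dimethyl acetal, the masked formyl carbon. No ring is closed here, the three-membered phenonium ring being only transient, and O1–C2 is left to steps 9 and 10. The one new stereocentre, C2 of the propanone, forms racemic without any controlling element, and none is needed since it ends as sp2 C3 of the furan. The step needs aryl migration to beat plain solvolysis at the α-carbon and oxidation of the arenes: the three oxygen donors ortho and para to the migrating carbon secure the first, and the second is held back because that ring has a single free position wedged between two alkoxy groups and the other ring is deactivated by its carbonyl group. Ligand exchange of the reagent with the C–I bond of the substrate should do no harm, since an aryl-λ3-iodane formed in this way is itself an oxidant for the enone and returns to the aryl iodide when it is used.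

Step 9
Reactants: 12 rac-keto dimethyl acetal
Product: 14 [4-(benzyloxy)-5-iodo-2,6-dimethoxy-2,3-dihydro-1-benzofuran-3-yl][4-(benzyloxy)-2-methoxyphenyl]methanone, via free phenol 13 (not isolated)
Conditions: TsOH·H2O (0.1 equiv), MeOH–CH2Cl2, rt to 40 °C
Reagents that add atoms: none
Why: Acid-catalysed transacetalisation: methanolysis removes the aryl MOM ether, and phenol 13 captures the oxocarbenium ion of the neighbouring dimethyl acetal (5-exo-trig) to give the kinetic cyclic methyl acetal, a known outcome for rearranged 2-(alkoxymethoxy)chalcones; catalytic acid leaves benzyl ethers and iodide alone, and the two racemic centres are of no consequence.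

Step 10
Reactants: 14 3-aroyl-2-methoxy-2,3-dihydrobenzofuran
Product: 16 4-(benzyloxy)-2-[4-(benzyloxy)-2-methoxyphenyl]-5-iodo-6-methoxy-1-benzofuran-3-carbaldehyde, via ring-opened enol ether 15 (not isolated)
Conditions: TsOH·H2O (1 equiv), (CF3)2CHOH, rt
Reagents that add atoms: none
Why: In the strongly ionising, weakly nucleophilic fluoroalcohol the acid reopens the cyclic acetal to 15, the phenol closes reversibly on the protonated aryl ketone (5-exo-trig, O1–C2), and dehydration gives the aromatic furan, whose exocyclic methoxycarbenium ion takes the released water back and loses methanol to show the formyl group; this is the known acid/fluoroalcohol switch from 3-acyl-2-methoxy-2,3-dihydrobenzofurans to 2-aryl-3-formylbenzofurans.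

Step 11
Reactants: 16 5-iodobenzofuran-3-carbaldehyde bis-benzyl ether; 17 2-methylbut-3-yn-2-ol
Product: 18 4-(benzyloxy)-2-[4-(benzyloxy)-2-methoxyphenyl]-5-(3-hydroxy-3-methylbut-1-yn-1-yl)-6-methoxy-1-benzofuran-3-carbaldehyde
Conditions: PdCl2(PPh3)2 (5 mol %), CuI (10 mol %), Et3N–DMF, 60 °C, argon
Reagents that add atoms: none
Why: Sonogashira coupling; iodides flanked by two alkoxy groups, such as 6- and 8-iodo-5,7-dialkoxyflavones, are known to couple with this slim alkyne, the aldehyde is inert to the amine/Cu/Pd system, and the benzyl group on O4 prevents cyclisation of an ortho-alkynylphenol.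

Step 12
Reactants: 18 alkynyl bis-benzyl ether
Product: 20 Ebenfuran VI, via saturated bis-benzyl ether 19 (not isolated)
Conditions: H2 (1 atm), 10% Pd/C, EtOAc, rt, stopped after uptake of 4 equiv of H2
Reagents that add atoms: none
Why: Heterogeneous hydrogenation followed by hydrogenolysis: the alkyne is saturated first (19), then both aryl benzyl ethers are cleaved, while the formyl group, a vinylogous ester carbonyl (O1–C2=C3–CHO) that also becomes hydrogen-bonded to the freed 4-OH, and the tetrasubstituted furan double bond are reduced much more slowly in a neutral aprotic solvent.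

**Compound list**

| No. | Name | SMILES | Role |
|---|---|---|---|
| 1 | 2,4,6-trimethoxybenzaldehyde | COc1cc(OC)c(C=O)c(OC)c1 | starting material |
| 2 | 2,6-dihydroxy-4-methoxybenzaldehyde | COc1cc(O)c(C=O)c(O)c1 | intermediate |
| 3 | 2-hydroxy-4-methoxy-6-(methoxymethoxy)benzaldehyde | COCOc1cc(OC)cc(O)c1C=O | intermediate |
| 4 | 2-hydroxy-3-iodo-4-methoxy-6-(methoxymethoxy)benzaldehyde | COCOc1cc(OC)c(I)c(O)c1C=O | intermediate |
| 5 | 2-(benzyloxy)-3-iodo-4-methoxy-6-(methoxymethoxy)benzaldehyde | O=Cc1c(OCc2ccccc2)c(I)c(OC)cc1OCOC | intermediate |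
| 6 | 2,4-dihydroxyacetophenone | CC(=O)c1ccc(O)cc1O | starting material |
| 7 | 4-(benzyloxy)-2-hydroxyacetophenone | CC(=O)c1ccc(OCc2ccccc2)cc1O | intermediate |
| 8 | 4-(benzyloxy)-2-methoxyacetophenone | CC(=O)c1ccc(OCc2ccccc2)cc1OC | intermediate |
| 9 | rac-1-[4-(benzyloxy)-2-methoxyphenyl]-3-[2-(benzyloxy)-3-iodo-4-methoxy-6-(methoxymethoxy)phenyl]-3-hydroxypropan-1-one (aldol adduct) | COc1cc(OCc2ccccc2)ccc1C(=O)CC(O)c1c(OCc2ccccc2)c(I)c(OC)cc1OCOC | intermediate |
| 10 | (E)-1-[4-(benzyloxy)-2-methoxyphenyl]-3-[2-(benzyloxy)-3-iodo-4-methoxy-6-(methoxymethoxy)phenyl]prop-2-en-1-one | COc1cc(OCc2ccccc2)ccc1C(=O)/C=C/c1c(OCc2ccccc2)c(I)c(OC)cc1OCOC | intermediate |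
| 11 | 3-methoxy-2-[phenyl(tosyloxy)-λ3-iodanyl] adduct of 10 (racemic, relative configuration of no consequence) | COc1cc(OCc2ccccc2)ccc1C(=O)C(C(OC)c1c(OCc2ccccc2)c(I)c(OC)cc1OCOC)I(c1ccccc1)OS(=O)(=O)c1ccc(C)cc1 | intermediate |
| 12 | rac-1-[4-(benzyloxy)-2-methoxyphenyl]-2-[2-(benzyloxy)-3-iodo-4-methoxy-6-(methoxymethoxy)phenyl]-3,3-dimethoxypropan-1-one | COc1cc(OCc2ccccc2)ccc1C(=O)C(C(OC)OC)c1c(OCc2ccccc2)c(I)c(OC)cc1OCOC | intermediate |
| 13 | rac-1-[4-(benzyloxy)-2-methoxyphenyl]-2-[2-(benzyloxy)-6-hydroxy-3-iodo-4-methoxyphenyl]-3,3-dimethoxypropan-1-one | COc1cc(OCc2ccccc2)ccc1C(=O)C(C(OC)OC)c1c(OCc2ccccc2)c(I)c(OC)cc1O | intermediate |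
| 14 | [4-(benzyloxy)-5-iodo-2,6-dimethoxy-2,3-dihydro-1-benzofuran-3-yl][4-(benzyloxy)-2-methoxyphenyl]methanone (racemic, C2/C3 diastereomers, both centres erased later) | COC1Oc2cc(OC)c(I)c(OCc3ccccc3)c2C1C(=O)c1ccc(OCc2ccccc2)cc1OC | intermediate |
| 15 | 1-[4-(benzyloxy)-2-methoxyphenyl]-2-[2-(benzyloxy)-6-hydroxy-3-iodo-4-methoxyphenyl]-3-methoxyprop-2-en-1-one (alkene geometry not fixed) | COC=C(C(=O)c1ccc(OCc2ccccc2)cc1OC)c1c(O)cc(OC)c(I)c1OCc1ccccc1 | intermediate |
| 16 | 4-(benzyloxy)-2-[4-(benzyloxy)-2-methoxyphenyl]-5-iodo-6-methoxy-1-benzofuran-3-carbaldehyde | COc1cc(OCc2ccccc2)ccc1-c1oc2cc(OC)c(I)c(OCc3ccccc3)c2c1C=O | intermediate |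
| 17 | 2-methylbut-3-yn-2-ol | C#CC(C)(C)O | starting material |
| 18 | 4-(benzyloxy)-2-[4-(benzyloxy)-2-methoxyphenyl]-5-(3-hydroxy-3-methylbut-1-yn-1-yl)-6-methoxy-1-benzofuran-3-carbaldehyde | COc1cc(OCc2ccccc2)ccc1-c1oc2cc(OC)c(C#CC(C)(C)O)c(OCc3ccccc3)c2c1C=O | intermediate |
| 19 | 4-(benzyloxy)-2-[4-(benzyloxy)-2-methoxyphenyl]-5-(3-hydroxy-3-methylbutyl)-6-methoxy-1-benzofuran-3-carbaldehyde | COc1cc(OCc2ccccc2)ccc1-c1oc2cc(OC)c(CCC(C)(C)O)c(OCc3ccccc3)c2c1C=O | intermediate |
| 20 | Ebenfuran VI, 4-hydroxy-2-(4-hydroxy-2-methoxyphenyl)-5-(3-hydroxy-3-methylbutyl)-6-methoxy-1-benzofuran-3-carbaldehyde | COc1cc(O)ccc1-c1oc2cc(OC)c(CCC(C)(C)O)c(O)c2c1C=O | target |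

**Step count**

Total step count: 12.
Longest linear sequence: 10 steps (1, 2, 3, 4, 7, 8, 9, 10, 11, 12, counted from compound 1).

**Steps most likely to fail**

Step 8.
- What may go wrong:
  - the iodane may engage the electron-rich rings or linger at the C–I bond instead of adding to a shielded, donor-rich enone;
  - the sulfonic acid released may strip the MOM group before migration and expose a phenol to the oxidant.
- Fallback: this leaves the route at 10 and reaches the same 1,2-diaryl C3 skeleton without any iodine(III) or thallium(III).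
  - Weitz–Scheffer epoxidation (H2O2, NaOH, MeOH–THF) should give the trans-epoxy ketone F1.
  - BF3·OEt2 in CH2Cl2 at low temperature opens F1 at the benzylic carbon that the trioxygenated ring stabilises. It triggers the 1,2-acyl shift typical of chalcone epoxides (Meinwald-type rearrangement), giving the 2-aryl-3-oxopropanal F2.
  - Catalytic TsOH in methanol then removes the MOM group and closes the cyclic methyl acetal, which rejoins the route at 14.

Step 10.
- What may go wrong:
  - ipso-protonation at the iodine-bearing carbon, activated by three oxygen donors, with loss or migration of iodine;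
  - solvolysis of the C4 benzyl ether in the ionising solvent;
  - irreversible loss of methanol from the cyclic acetal before it reopens, which would aromatise the ring with the aroyl group on C3.
- Fallback: this takes both the halogen and the O4 benzyl group out of the acid step and starts from 2.
  - Excess MOMCl and iPr2NEt give the symmetric 4-methoxy-2,6-bis(methoxymethoxy)benzaldehyde F3.
  - Condensation with 8 as in step 7 gives the chalcone F4.
  - The rearrangement of step 8 gives the keto acetal F5.
  - TsOH in methanol frees two equivalent phenols, either of which closes to the hydroxy cyclic acetal F6.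
  - TsOH in (CF3)2CHOH gives the 4-hydroxybenzofuran-3-carbaldehyde F7.
  - Iodination with BnMe3N·ICl2 and CaCO3 is then directed ortho to the phenol chelated to the formyl group, the pattern known from the 6-iodination of 5-hydroxy-7-alkoxyflavones. It gives the 5-iodo phenol F8.
  - BnBr and K2CO3 in DMF bring the material back to 16.

Step 12.
- What may go wrong:
  - over-reduction of the formyl group while the hindered C4 benzyl ether is still being cleaved;
  - hydrogenolysis of the propargylic C–O bond before the triple bond is saturated.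
- Fallback: this removes hydrogen from the endgame altogether and sets out from 16, before the acid-sensitive tertiary alcohol is present.
  - BCl3 with pentamethylbenzene as cation scavenger (CH2Cl2, −78 °C) cleaves both benzyl ethers and keeps iodide, aldehyde and the non-chelated methyl ethers. It gives the iodo bis-phenol F9.
  - Separately, hydroboration of commercial 2-methylbut-3-en-2-ol with 9-BBN-H gives the B-alkyl borane F10. Enough reagent is used to allow for the hydroxyl group, and the excess hydride is destroyed by the aqueous base.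
  - A B-alkyl Suzuki–Miyaura coupling of F9 with F10 (PdCl2(dppf), aq. K3PO4, DMF–THF, 50 °C) installs the saturated chain directly and arrives at 20.

**Further compounds**

F1 | step 8 | trans-(racemic)-[4-(benzyloxy)-2-methoxyphenyl]{3-[2-(benzyloxy)-3-iodo-4-methoxy-6-(methoxymethoxy)phenyl]oxiran-2-yl}methanone | COc1cc(OCc2ccccc2)ccc1C(=O)[C@H]1O[C@@H]1c1c(OCc2ccccc2)c(I)c(OC)cc1OCOC
F2 | step 8 | rac-3-[4-(benzyloxy)-2-methoxyphenyl]-2-[2-(benzyloxy)-3-iodo-4-methoxy-6-(methoxymethoxy)phenyl]-3-oxopropanal | COc1cc(OCc2ccccc2)ccc1C(=O)C(C=O)c1c(OCc2ccccc2)c(I)c(OC)cc1OCOC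
F3 | step 10 | 4-methoxy-2,6-bis(methoxymethoxy)benzaldehyde | COCOc1cc(OC)cc(OCOC)c1C=O
F4 | step 10 | (E)-1-[4-(benzyloxy)-2-methoxyphenyl]-3-[4-methoxy-2,6-bis(methoxymethoxy)phenyl]prop-2-en-1-one | COc1cc(OCc2ccccc2)ccc1C(=O)/C=C/c1c(OCOC)cc(OC)cc1OCOC
F5 | step 10 | rac-1-[4-(benzyloxy)-2-methoxyphenyl]-3,3-dimethoxy-2-[4-methoxy-2,6-bis(methoxymethoxy)phenyl]propan-1-one | COc1cc(OCc2ccccc2)ccc1C(=O)C(C(OC)OC)c1c(OCOC)cc(OC)cc1OCOC
F6 | step 10 | [4-(benzyloxy)-2-methoxyphenyl](4-hydroxy-2,6-dimethoxy-2,3-dihydro-1-benzofuran-3-yl)methanone (racemic diastereomers) | COC1Oc2cc(OC)cc(O)c2C1C(=O)c1ccc(OCc2ccccc2)cc1OC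
F7 | step 10 | 2-[4-(benzyloxy)-2-methoxyphenyl]-4-hydroxy-6-methoxy-1-benzofuran-3-carbaldehyde | COc1cc(OCc2ccccc2)ccc1-c1oc2cc(OC)cc(O)c2c1C=O
F8 | step 10 | 2-[4-(benzyloxy)-2-methoxyphenyl]-4-hydroxy-5-iodo-6-methoxy-1-benzofuran-3-carbaldehyde | COc1cc(OCc2ccccc2)ccc1-c1oc2cc(OC)c(I)c(O)c2c1C=O
F9 | step 12 | 4-hydroxy-2-(4-hydroxy-2-methoxyphenyl)-5-iodo-6-methoxy-1-benzofuran-3-carbaldehyde | COc1cc(O)ccc1-c1oc2cc(OC)c(I)c(O)c2c1C=O
F10 | step 12 | 4-(9-borabicyclo[3.3.1]nonan-9-yl)-2-methylbutan-2-ol | CC(C)(O)CCB1C2CCCC1CCC2
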